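**Retrosynthetic overview**
- The target comes from hydrogenolysis of the O7 and O3' benzyl ethers of 7,3'-di-O-benzylquercetin 3,4'-bissulfate. That compound comes from 7,3'-di-O-benzylquercetin and Me3N·SO3 by forming the O3–S and O4'–S bonds in one operation.
- The strategy rests on the C5–OH of ring A, held in a six-membered hydrogen-bonded chelate (O5–H···O=C4–C4a–C5) to the C4 carbonyl of ring C. This takes O5 out of play, and benzyl ethers block O7 and O3'.
- 7,3'-Di-O-benzylquercetin comes from acid removal of two MOM groups (O5, O4') from the flavonol made by Algar–Flynn–Oyamada oxidative cyclisation of a 2'-hydroxychalcone. The chalcone comes from a Claisen–Schmidt condensation of 4'-O-benzyl-6'-O-MOM-phloroacetophenone with 3-benzyloxy-4-(MOM-oxy)benzaldehyde.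
- Ring order: rings A and B are bought with the starting arenes; ring C (the pyranone) is the only ring formed (step 5). The target has no stereocentre.

Key step: step 7

Remark (assumption): the sulfate monoesters are drawn and named as the free acids, as the target is drawn; they would be formed, purified and stored as their dipotassium salts, and the counter-ion is not counted as part of the compound.

**Route**

Step 1
Reactants: 1 2',4',6'-trihydroxyacetophenone; 2 benzyl bromide
Product: 3 1-[4-(benzyloxy)-2,6-dihydroxyphenyl]ethanone
Conditions: BnBr (1.0 equiv), K2CO3 (1.0 equiv), DMF, 0 °C to rt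
Reagents that add atoms: benzyl bromide (compound 2), BrCc1ccccc1
Why: Williamson ether synthesis in which the 4'-OH, para to the acetyl group and not hydrogen-bonded to it, is the most acidic and most nucleophilic phenol, so one equivalent of base and of halide should benzylate it before the two chelated ortho hydroxyls.

Step 2
Reactants: 3 1-[4-(benzyloxy)-2,6-dihydroxyphenyl]ethanone
Product: 4 1-[4-(benzyloxy)-2-hydroxy-6-(methoxymethoxy)phenyl]ethanone
Conditions: MOMCl (1.1 equiv), iPr2NEt (1.5 equiv), CH2Cl2, 0 °C to rt
Reagents that add atoms: chloromethyl methyl ether (MOMCl), COCCl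
Why: O-alkylation of a phenol with an α-chloro ether (MOM protection); once one of the two equivalent ortho hydroxyls is alkylated, the other is locked in a hydrogen bond to the ketone and should not react under amine-base conditions.

Step 3
Reactants: 5 3-(benzyloxy)-4-hydroxybenzaldehyde
Product: 6 3-(benzyloxy)-4-(methoxymethoxy)benzaldehyde
Conditions: MOMCl (1.3 equiv), iPr2NEt (2 equiv), CH2Cl2, 0 °C to rt
Reagents that add atoms: chloromethyl methyl ether (MOMCl), COCCl
Why: MOM protection of the only free phenol by O-alkylation, which leaves the aldehyde and the benzyl ether untouched and masks the acidic 4-OH that would otherwise deactivate the aldehyde in the aldol step.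

Step 4
Reactants: 4 1-[4-(benzyloxy)-2-hydroxy-6-(methoxymethoxy)phenyl]ethanone; 6 3-(benzyloxy)-4-(methoxymethoxy)benzaldehyde
Product: 7 (E)-1-[4-(benzyloxy)-2-hydroxy-6-(methoxymethoxy)phenyl]-3-[3-(benzyloxy)-4-(methoxymethoxy)phenyl]prop-2-en-1-one
Conditions: 50% aq. KOH, EtOH, rt
Reagents that add atoms: none
Why: Claisen–Schmidt condensation of the methyl ketone enolate with a non-enolisable aldehyde, where E1cB loss of water gives the conjugated enone as the thermodynamically favoured E isomer and the MOM and benzyl ethers are stable to base.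

Step 5
Reactants: 7 (E)-2'-hydroxychalcone
Product: 9 7,3'-di-O-benzyl-5,4'-di-O-(methoxymethyl)quercetin, via trans-dihydroflavonol 8 (not isolated)
Conditions: 30% H2O2, 2 M NaOH, MeOH/THF, 0 °C to rt
Reagents that add atoms: hydrogen peroxide, OO
Why: Algar–Flynn–Oyamada reaction, in which the 2'-phenoxide closes ring C at the β-carbon (6-endo) with oxygenation of the α-carbon by hydroperoxide to give dihydroflavonol 8 (trans, racemic), whose two transient stereocentres are erased when alkaline peroxide dehydrogenates it to the flavonol; the para-alkoxy donor on ring B favours β-closure over the aurone pathway.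

Step 6
Reactants: 9 7,3'-di-O-benzyl-5,4'-di-O-(methoxymethyl)quercetin
Product: 10 7,3'-di-O-benzylquercetin
Conditions: 3 M aq. HCl, MeOH/THF, 50 °C
Reagents that add atoms: none
Why: acid-catalysed acetal cleavage (MOM deprotection) frees the 5- and 4'-hydroxyls, while aryl benzyl ethers and the flavonol core are stable to dilute acid at this temperature.

Step 7
Reactants: 10 7,3'-di-O-benzylquercetin; 11 sulfur trioxide–trimethylamine complex
Product: 12 7,3'-di-O-benzylquercetin 3,4'-bissulfate
Conditions: 11 (5 equiv), K2CO3 (6 equiv), DMF, Ar, rt to 40 °C; C18 reverse-phase chromatography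
Reagents that add atoms: sulfur trioxide–trimethylamine complex (compound 11), C[N+](C)(C)S(=O)(=O)[O-]
Why: This is sulfuryl transfer from an amine–SO3 complex to oxyanions, the standard sulfation of phenols and flavonols: carbonate ionises the 4'-OH and the acidic enolic 3-OH, and each oxyanion attacks sulfur of Me3N+–SO3− and expels trimethylamine to give a sulfate monoester anion that is stable to base. Two O–S bonds are formed in one operation; no ring is closed and no stereocentre is made. The step needs site selectivity among three free hydroxyls, and the substrate secures it because the 5-OH sits in a six-membered hydrogen-bonded chelate with the C4 carbonyl, is hardly ionised by K2CO3 and is a poor nucleophile. The 3-OH is also hydrogen-bonded to that carbonyl, but through a weaker five-membered chelate, and it is acidic enough to be ionised and sulfated. O7 and O3', the other reactive oxygens of quercetin, are blocked as benzyl ethers, so the only oxygens that should react are the two that carry sulfate in the target. A moderate excess of reagent, mild base and a low temperature should keep O5 free, and argon protects the air-sensitive flavonol 3-oxyanion until the 4'-monosulfate, expected to form first, has been consumed.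

Step 8
Reactants: 12 7,3'-di-O-benzylquercetin 3,4'-bissulfate
Product: 13 quercetin 3,4'-bissulfate
Conditions: H2 (1 atm), 10% Pd/C, MeOH/H2O, pH 7 potassium phosphate buffer, rt
Reagents that add atoms: none
Why: catalytic hydrogenolysis of the two benzylic C–O bonds frees the 7- and 3'-hydroxyls, while sulfate monoester anions and the tetrasubstituted C2=C3 bond of the chromenone should be inert at one atmosphere, and the neutral buffer prevents acid-catalysed loss of sulfate.

**Compound list**

1 | 2',4',6'-trihydroxyacetophenone | CC(=O)c1c(O)cc(O)cc1O | starting material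
2 | benzyl bromide | BrCc1ccccc1 | starting material
3 | 1-[4-(benzyloxy)-2,6-dihydroxyphenyl]ethanone | CC(=O)c1c(O)cc(OCc2ccccc2)cc1O | intermediate
4 | 1-[4-(benzyloxy)-2-hydroxy-6-(methoxymethoxy)phenyl]ethanone | CC(=O)c1c(O)cc(OCc2ccccc2)cc1OCOC | intermediate
5 | 3-(benzyloxy)-4-hydroxybenzaldehyde | O=Cc1ccc(O)c(OCc2ccccc2)c1 | starting material
6 | 3-(benzyloxy)-4-(methoxymethoxy)benzaldehyde | O=Cc1ccc(OCOC)c(OCc2ccccc2)c1 | intermediate
7 | (E)-1-[4-(benzyloxy)-2-hydroxy-6-(methoxymethoxy)phenyl]-3-[3-(benzyloxy)-4-(methoxymethoxy)phenyl]prop-2-en-1-one | COCOc1ccc(/C=C/C(=O)c2c(O)cc(OCc3ccccc3)cc2OCOC)cc1OCc1ccccc1 | intermediate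
8 | trans-7-(benzyloxy)-2-[3-(benzyloxy)-4-(methoxymethoxy)phenyl]-3-hydroxy-5-(methoxymethoxy)chroman-4-one (racemic; the 2R,3R enantiomer is drawn) | O=C1[C@H](O)[C@@H](c2ccc(OCOC)c(OCc3ccccc3)c2)Oc2cc(OCc3ccccc3)cc(OCOC)c12 | intermediate (not isolated)
9 | 7-(benzyloxy)-2-[3-(benzyloxy)-4-(methoxymethoxy)phenyl]-3-hydroxy-5-(methoxymethoxy)-4H-chromen-4-one | O=c1c(O)c(-c2ccc(OCOC)c(OCc3ccccc3)c2)oc2cc(OCc3ccccc3)cc(OCOC)c12 | intermediate
10 | 7,3'-di-O-benzylquercetin (7-(benzyloxy)-2-[3-(benzyloxy)-4-hydroxyphenyl]-3,5-dihydroxy-4H-chromen-4-one) | O=c1c(O)c(-c2ccc(O)c(OCc3ccccc3)c2)oc2cc(OCc3ccccc3)cc(O)c12 | intermediate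
11 | sulfur trioxide–trimethylamine complex | C[N+](C)(C)S(=O)(=O)[O-] | starting material
12 | 7,3'-di-O-benzylquercetin 3,4'-bissulfate | O=c1c(OS(=O)(=O)O)c(-c2ccc(OS(=O)(=O)O)c(OCc3ccccc3)c2)oc2cc(OCc3ccccc3)cc(O)c12 | intermediate
13 | quercetin 3,4'-bissulfate | O=c1c(OS(=O)(=O)O)c(-c2ccc(OS(=O)(=O)O)c(O)c2)oc2cc(O)cc(O)c12 | target

**Step count**

Total step count: 8. Longest linear sequence: 7 steps (steps 1, 2, 4, 5, 6, 7, 8); step 3 is a one-step branch.

**Steps most likely to fail, with fallbacks**

Step 7 (key step). The sulfation may stall after the first sulfuryl transfer, so that the 3-hydroxyl remains free. If it is forced with more reagent and heat, the chelated 5-hydroxyl may start to react. The dianionic product may also be hard to separate from inorganic salts and partly sulfated material. The fallback changes from direct sulfation to a protected sulfate. Starting from 10, reaction with 2,2,2-trichloroethyl chlorosulfate, Et3N and catalytic DMAP in THF should give the neutral 7,3'-di-O-benzylquercetin 3,4'-bis(2,2,2-trichloroethyl sulfate) F1, which can be purified on silica and checked for regiochemistry before the charge is revealed. Reductive cleavage of both trichloroethyl groups with Zn dust and ammonium formate in MeOH, which leaves benzyl ethers alone, would then give the bissulfate and return to the route at 12.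

Step 5. The ring closure may take the α-carbon instead of the β-carbon (5-exo instead of 6-endo), which leads to an aurone; this is the known weakness of the Algar–Flynn–Oyamada reaction when the chalcone carries a 6'-alkoxy group. The fallback separates ring closure from C3 oxygenation. Starting from 7, oxidative cyclisation with I2 in pyridine at about 100 °C (the base takes up HI so the MOM ethers persist) should give 7-(benzyloxy)-2-[3-(benzyloxy)-4-(methoxymethoxy)phenyl]-5-(methoxymethoxy)-4H-chromen-4-one F2. Dimethyldioxirane in acetone/CH2Cl2 at 0 °C should epoxidise the C2=C3 bond to the flavone 2,3-epoxide F3. A catalytic amount of p-TsOH in CH2Cl2 should open the epoxide at C2 and, after loss of the C3 proton, give the 3-hydroxyflavone, returning to the route at 9.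

Step 1. The alkylation may run on to the 2',4'-dibenzyl ether, or benzylate the electron-rich ring at carbon, so that the mono-ether is formed inefficiently. The fallback gives up mono-alkylation and differentiates O5 later. Starting from 1, benzyl bromide (2.2 equiv) and K2CO3 in DMF should stop cleanly at 1-[2,4-bis(benzyloxy)-6-hydroxyphenyl]ethanone F4, because the last hydroxyl is chelated. Claisen–Schmidt condensation with 6 (KOH, EtOH) should give the (E)-chalcone F5, and alkaline H2O2 the flavonol 5,7-bis(benzyloxy)-2-[3-(benzyloxy)-4-(methoxymethoxy)phenyl]-3-hydroxy-4H-chromen-4-one F6. Concentrated HCl in acetic acid at about 40 °C should then cleave the 5-O-benzyl ether, which lies peri to the C4 carbonyl and is activated by it, together with the MOM group, while the 7- and 3'-benzyl ethers remain. This returns to the route at 10.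

**Further compounds**

F1 | step 7 | 7,3'-di-O-benzylquercetin 3,4'-bis(2,2,2-trichloroethyl sulfate) | O=c1c(OS(=O)(=O)OCC(Cl)(Cl)Cl)c(-c2ccc(OS(=O)(=O)OCC(Cl)(Cl)Cl)c(OCc3ccccc3)c2)oc2cc(OCc3ccccc3)cc(O)c12
F2 | step 5 | 7-(benzyloxy)-2-[3-(benzyloxy)-4-(methoxymethoxy)phenyl]-5-(methoxymethoxy)-4H-chromen-4-one | O=c1cc(-c2ccc(OCOC)c(OCc3ccccc3)c2)oc2cc(OCc3ccccc3)cc(OCOC)c12
F3 | step 5 | 2,3-epoxide of F2 (cis-fused oxirane, racemic; one enantiomer drawn) | O=C1[C@H]2O[C@@]2(c2ccc(OCOC)c(OCc3ccccc3)c2)Oc2cc(OCc3ccccc3)cc(OCOC)c12
F4 | step 1 | 1-[2,4-bis(benzyloxy)-6-hydroxyphenyl]ethanone | CC(=O)c1c(O)cc(OCc2ccccc2)cc1OCc1ccccc1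
F5 | step 1 | (E)-1-[2,4-bis(benzyloxy)-6-hydroxyphenyl]-3-[3-(benzyloxy)-4-(methoxymethoxy)phenyl]prop-2-en-1-one | COCOc1ccc(/C=C/C(=O)c2c(O)cc(OCc3ccccc3)cc2OCc2ccccc2)cc1OCc1ccccc1
F6 | step 1 | 5,7-bis(benzyloxy)-2-[3-(benzyloxy)-4-(methoxymethoxy)phenyl]-3-hydroxy-4H-chromen-4-one | O=c1c(O)c(-c2ccc(OCOC)c(OCc3ccccc3)c2)oc2cc(OCc3ccccc3)cc(OCc3ccccc3)c12
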